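**Plan**
- **Cuts:** the ester C–O between the C3 carboxyl and (R)-danshensu. Then the C4 lactate arm, taken back through a caffeoyl enol ester C=C to a C4 aldehyde. Then C7–O to C7–Si, the benzene bonds C3a–C7a, C4–C5 and C6–C7, and last C2–C3.
- **Enabling feature:** the benzofuran benzene ring has four contiguous substituted carbons (C4 chain, C3a–C3, C7a–O1, C7–OH) next to two adjacent CH groups (C5, C6). C3a and C7a are bridged by only three atoms (C3, C2, O1). The bicycle is therefore a 1,6-diyne (internal alkyne plus ynol ether) joined to acetylene.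
- **Forward order:** ynone, propargylic mesylate, C2–C3 bond by propargylation, O-alkynylation. The dihydrofuran and benzene rings then close together in one step, followed by Si to OH, the lactate arm, the danshensu ester and acidolysis.
- **Stereochemistry:** C3 comes by chirality transfer from an (S)-propargylic mesylate made by asymmetric transfer hydrogenation. C2 comes from the anti preference of the closed allenylzinc transition state. The lactate carbinol comes from catalyst-controlled Rh-DuPhos hydrogenation, and the fourth centre from (R)-danshensu.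
- **Protection:** catechols as diphenylmethylene ketals, acids as tert-butyl esters and C7–OH as MOM, all removed by TFA. C3 stays as CH2OPMB until no base is needed any more, because a C3 ester could open the ring by E1cB.

Key step: step 14

Remark: Ar = 2,2-diphenyl-1,3-benzodioxol-5-yl, PMB = 4-methoxybenzyl, MOM = methoxymethyl. Benzofuran numbering is also used for the acyclic precursors. Danshensu is taken as the free acid, and the olefination product is carried on as an E/Z mixture because both isomers should be reduced in the same sense.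

Step 1
Reactants: 1 3,4-dihydroxybenzaldehyde
Product: 2 2,2-diphenyl-1,3-benzodioxole-5-carbaldehyde (ArCHO)
Conditions: Ph2CCl2, K2CO3, MeCN, 60 °C
Reagents that add atoms: dichlorodiphenylmethane, ClC(Cl)(c1ccccc1)c1ccccc1
Why: Cyclic ketal formation by double O-alkylation of the catechol with a gem-dichloride (Williamson type) should give a mask that tolerates KH, n-BuLi, fluoride, peroxide and H2/Rh but leaves with TFA.

Step 2
Reactants: 2 ArCHO; 3 malonic acid
Product: 4 (E)-3-Ar-prop-2-enoic acid (ketal-protected caffeic acid)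
Conditions: pyridine, piperidine (cat.), 90 °C
Reagents that add atoms: none
Why: Knoevenagel–Doebner condensation with in situ decarboxylation should give only the thermodynamically favoured E-cinnamic acid.

Step 3
Reactants: 5 tert-butyl 2-(dimethoxyphosphoryl)acetate
Product: 6 tert-butyl 2-diazo-2-(dimethoxyphosphoryl)acetate
Conditions: p-ABSA, DBU, MeCN, 0 °C → rt
Reagents that add atoms: 4-acetamidobenzenesulfonyl azide, CC(=O)Nc1ccc(cc1)S(=O)(=O)N=[N+]=[N-]
Why: Regitz diazo transfer works on this doubly activated methylene with an amidine base.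

Step 4
Reactants: 6 diazophosphonoacetate; 4 protected caffeic acid
Product: 7 tert-butyl 2-(dimethoxyphosphoryl)-2-{[(E)-3-Ar-prop-2-enoyl]oxy}acetate (racemic)
Conditions: Rh2(OAc)4 (1 mol %), toluene, 80 °C, slow addition of 6
Reagents that add atoms: none
Why: Rh(II)-carbenoid O–H insertion into a carboxylic acid is faster than cyclopropanation of the electron-poor cinnamate C=C, and the new centre needs no control because it becomes sp2 in step 18.

Step 5
Reactants: 8 (R)-danshensu
Product: 9 tert-butyl (2R)-3-(3,4-dihydroxyphenyl)-2-hydroxypropanoate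
Conditions: Cl3CC(=NH)Ot-Bu, THF/cyclohexane, rt
Reagents that add atoms: tert-butyl 2,2,2-trichloroacetimidate, CC(C)(C)OC(=N)C(Cl)(Cl)Cl
Why: Trichloroacetimidate tert-butylation is triggered by the carboxylic acid itself, so the phenols and the carbinol stay free and the chiral-pool (R) centre is not touched.

Step 6
Reactants: 9 danshensu tert-butyl ester
Product: 10 tert-butyl (2R)-3-Ar-2-hydroxypropanoate
Conditions: Ph2CCl2, K2CO3, MeCN, rt → 50 °C
Reagents that add atoms: dichlorodiphenylmethane, ClC(Cl)(c1ccccc1)c1ccccc1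
Why: This is the same base-mediated catechol ketalisation as in step 1, where only the 1,2-diphenol can close the five-membered ketal, so the secondary OH stays free and the base-stable tert-butyl ester survives.

Step 7
Reactants: 11 4-methoxybenzyl alcohol; 12 2-chloro-N-methoxy-N-methylacetamide
Product: 13 N-methoxy-2-[(4-methoxybenzyl)oxy]-N-methylacetamide
Conditions: NaH, THF, 0 °C → rt
Reagents that add atoms: none
Why: In this Williamson ether synthesis, SN2 at the activated alpha-chloro amide is much faster than attack of the alkoxide on the Weinreb carbonyl.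

Step 8
Reactants: 14 3,3-diethoxyprop-1-yne; 13 Weinreb amide
Product: 16 5,5-diethoxy-1-[(4-methoxybenzyl)oxy]pent-3-yn-2-one, via lithium 3,3-diethoxypropynide 15 (not isolated)
Conditions: n-BuLi, THF, −78 °C; 13, −78 → −20 °C; inverse quench into cold aq NaH2PO4
Reagents that add atoms: none
Why: In this Weinreb ketone synthesis the chelated tetrahedral adduct stops at the ynone stage, and the cold buffered quench keeps the liberated amine from adding to the ynone and spares the acetal.

Step 9
Reactants: 16 ynone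
Product: 17 (2S)-5,5-diethoxy-1-[(4-methoxybenzyl)oxy]pent-3-yn-2-ol
Conditions: Ru[(R,R)-TsDPEN](p-cymene) (1 mol %), i-PrOH, rt
Reagents that add atoms: none
Why: In the Noyori asymmetric transfer hydrogenation of an ynone the alkynyl group takes the place of the aryl group in the CH/π-controlled transition state, so the (R,R)-catalyst should give the carbinol that is (S) here because CH2OPMB outranks the alkyne.

Step 10
Reactants: 17 (S)-propargylic alcohol
Product: 18 (2S)-5,5-diethoxy-1-[(4-methoxybenzyl)oxy]pent-3-yn-2-yl methanesulfonate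
Conditions: MsCl, Et3N, CH2Cl2, −78 → 0 °C, used crude
Reagents that add atoms: methanesulfonyl chloride, CS(=O)(=O)Cl
Why: Sulfonylation at oxygen leaves the C–O bond and hence the (S) configuration intact.

Step 11
Reactants: 18 (S)-mesylate; 2 ArCHO
Product: 20 (1S,2R)-5,5-diethoxy-1-Ar-2-(PMBOCH2)pent-3-yn-1-ol (anti), via (aS)-allenyl(ethyl)zinc 19 (not isolated)
Conditions: Pd(OAc)2 (5 mol %), PPh3 (5 mol %), Et2Zn (3 equiv), THF, −78 → −20 °C
Reagents that add atoms: none
Why: In the Marshall propargylation Pd(0) displaces the mesylate anti-SN2′, Et2Zn transmetalates with retention and the allenylzinc adds to the aldehyde through a closed SE2′ transition state, so C3 is set by chirality transfer (net inversion) and C2 by the anti preference that keeps Ar away from CH2OPMB, any syn isomer being removed by chromatography.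

Step 12
Reactants: 20 anti alcohol; 21 trichloroethylene
Product: 22 (E)-1,2-dichlorovinyl ether of 20
Conditions: KH, THF, 0 °C; Cl2C=CHCl, −78 °C → rt
Reagents that add atoms: none
Why: In the first stage of the Greene ynol ether synthesis the potassium alkoxide adds anti to dichloroacetylene released from trichloroethylene, which gives the E-dichlorovinyl ether without touching the C2–O bond, and the fully substituted alkyne offers no acidic C–H.

Step 13
Reactants: 22 dichlorovinyl ether
Product: 25 [benzyl(dimethyl)silyl]ethynyl ether of 20 (the 1,6-diyne), via chloroethynyl ether 23 (not isolated), via lithioethynyl ether 24 (not isolated)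
Conditions: n-BuLi (2.3 equiv), THF, −78 → −40 °C; BnMe2SiCl, −78 → 0 °C; Et3N-deactivated silica
Reagents that add atoms: benzylchlorodimethylsilane, C[Si](C)(Cl)Cc1ccccc1
Why: In the second stage of the same synthesis n-BuLi eliminates HCl, exchanges the alkynyl chloride for lithium and the alkoxyacetylide is C-silylated, the vinyl C–H being far more acidic than any other site at −78 °C.

Step 14
Reactants: 25 1,6-diyne; 26 acetylene
Product: 27 (2S,3R)-7-[benzyl(dimethyl)silyl]-4-(diethoxymethyl)-2-Ar-3-(PMBOCH2)-2,3-dihydro-1-benzofuran (trans)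
Conditions: RhCl(PPh3)3 (10 mol %), HC≡CH (1 atm), toluene, 20 → 40 °C, slow addition of 25
Reagents that add atoms: none
Why: Proposed new method: Rh(I) binds both alkynes of 25 and oxidative cyclisation joins the two alkyne carbons next to the C3–C2–O1 tether (C3a–C7a) to a rhodacyclopentadiene fused to the new 2,3-dihydrofuran, so this ring closes in the five-membered exo,exo mode that a three-atom tether favours. Acetylene then coordinates, inserts into a Rh–C bond (C4–C5 or C6–C7) and reductive elimination makes the last bond, which closes the benzene ring as a formal [2+2+2] cycloaddition. The closest known reaction types are Rh(I)-catalysed [2+2+2] cycloadditions of ynamide-tethered 1,6-diynes with acetylene to indolines and of aryl alkynyl ether 1,6-diynes to dibenzofurans, whereas a silyl-capped sec-alkyl ynol ether in the tether has not been shown. No stereocentre is made, since C2 and C3 are spectators on the tether and their anti relation becomes the trans relation of Ar and CH2OPMB on the ring. The step needs selectivity for acetylene over a second diyne and poses no regiochemical question, because both diyne termini are blocked by SiMe2Bn and CH(OEt)2, acetylene is small, symmetrical and in excess, and slow addition keeps 25 dilute. The silyl cap tames the ynol ether, and a bath at or below 40 °C should keep retro-ene loss of ketene and the [3,3] shift of the benzylic alkynyl ether slow.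

Step 15
Reactants: 27 arylsilane
Product: 29 (2S,3R)-4-(diethoxymethyl)-2-Ar-3-(PMBOCH2)-2,3-dihydro-1-benzofuran-7-ol, via aryldimethylsilanol 28 (not isolated)
Conditions: TBAF, THF, 0 °C; then 30 % H2O2, KHCO3, MeOH, rt
Reagents that add atoms: hydrogen peroxide, OO
Why: In the Tamao–Fleming oxidation fluoride cleaves the benzyl–Si bond, which is far more fluoride-labile than aryl–Si, and the aryl group of the silanol then migrates from Si to peroxide oxygen, so the hydroxyl appears exactly at C7 while acetal, PMB ether and ketal are inert to basic peroxide.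

Step 16
Reactants: 29 phenol
Product: 30 (2S,3R)-4-(diethoxymethyl)-7-(methoxymethoxy)-2-Ar-3-(PMBOCH2)-2,3-dihydro-1-benzofuran
Conditions: MOMCl, i-Pr2NEt, CH2Cl2, 0 °C → rt
Reagents that add atoms: chloromethyl methyl ether, COCCl
Why: This standard phenol O-alkylation installs MOM, which blocks the phenoxide that would deactivate the para aldehyde in step 18 and falls off with TFA at the end.

Step 17
Reactants: 30 acetal
Product: 31 (2S,3R)-7-(methoxymethoxy)-2-Ar-3-(PMBOCH2)-2,3-dihydro-1-benzofuran-4-carbaldehyde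
Conditions: PPTS (cat.), acetone/H2O, rt
Reagents that add atoms: water, O
Why: In this acid-catalysed acetal hydrolysis the oxocarbenium ion para to OMOM forms so easily that catalytic PPTS suffices, which leaves the aryl MOM ether, the diaryl ketal and the PMB ether alone.

Step 18
Reactants: 31 aldehyde; 7 caffeoyloxy phosphonate
Product: 32 tert-butyl 2-{[(E)-3-Ar-prop-2-enoyl]oxy}-3-[(2S,3R)-7-(methoxymethoxy)-2-Ar-3-(PMBOCH2)-2,3-dihydro-1-benzofuran-4-yl]prop-2-enoate (E/Z mixture at the enol ester C=C)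
Conditions: LiCl, DBU, MeCN/THF, 0 °C → rt
Reagents that add atoms: none
Why: In this Horner–Wadsworth–Emmons olefination under Masamune–Roush conditions the acidic alpha-acyloxyphosphonate needs only an amidine base, and with C3 still at the alcohol level there is no acidic C3–H that could open the ring by E1cB.

Step 19
Reactants: 32 enol ester
Product: 33 tert-butyl (2R)-2-{[(E)-3-Ar-prop-2-enoyl]oxy}-3-[(2S,3R)-7-(methoxymethoxy)-2-Ar-3-(PMBOCH2)-2,3-dihydro-1-benzofuran-4-yl]propanoate
Conditions: [((R,R)-Et-DuPhos)Rh(cod)]BF4 (2–5 mol %), H2 (4–6 bar), CH2Cl2/MeOH, rt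
Reagents that add atoms: none
Why: In the Rh-DuPhos asymmetric hydrogenation of an alpha-acyloxyacrylate the enol ester C=C and its acyl C=O chelate the cationic Rh, which should set the new (R) carbinol centre under catalyst control (the (R,R)-ligand is chosen by analogy with enamides, and both alkene isomers react in the same sense) and leave the non-chelating caffeoyl C=C, the PMB ether and the ketals untouched.

Step 20
Reactants: 33 PMB ether
Product: 34 tert-butyl (2R)-2-{[(E)-3-Ar-prop-2-enoyl]oxy}-3-[(2S,3R)-3-(hydroxymethyl)-7-(methoxymethoxy)-2-Ar-2,3-dihydro-1-benzofuran-4-yl]propanoate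
Conditions: DDQ, CH2Cl2/pH 7 buffer, 0 °C
Reagents that add atoms: none
Why: Oxidative PMB cleavage by DDQ (hydride abstraction from the most electron-rich benzylic ether CH2) under buffered conditions spares the esters, MOM, the ketals and the cinnamate.

Step 21
Reactants: 34 primary alcohol
Product: 36 (2S,3S)-4-[(2R)-3-tert-butoxy-2-{[(E)-3-Ar-prop-2-enoyl]oxy}-3-oxopropyl]-7-(methoxymethoxy)-2-Ar-2,3-dihydro-1-benzofuran-3-carboxylic acid, via 3-carbaldehyde 35 (not isolated)
Conditions: TEMPO (cat.), PhI(OAc)2, MeCN/H2O, rt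
Reagents that add atoms: water, O
Why: TEMPO/PhI(OAc)2 oxidation in aqueous MeCN takes the primary alcohol through the aldehyde hydrate to the acid under weakly acidic conditions, so no base is present to eliminate or epimerise the beta-aryloxy aldehyde, and trans is the stable arrangement anyway.

Step 22
Reactants: 36 C3 acid; 10 protected danshensu
Product: 37 fully protected target (C3 ester of 36 with the carbinol of 10)
Conditions: EDC·HCl, DMAP (cat.), CH2Cl2, 0 °C → rt
Reagents that add atoms: none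
Why: In the Steglich esterification the (R) carbinol of 10 reacts at oxygen with retention, and any enolisation at C3 returns to the favoured trans isomer.

Step 23
Reactants: 37 fully protected target
Product: 38 CNP0201431.1 (target)
Conditions: TFA/CH2Cl2/H2O, 0 °C → rt, Ar; reversed-phase purification
Reagents that add atoms: none
Why: In the global acidolysis the ketals and MOM hydrolyse via stabilised oxocarbenium ions and the tert-butyl esters lose isobutene (E1), while the secondary alkyl esters, the E-alkene and the four stereocentres should not be affected by cold aqueous TFA.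

**Compound list**
1 | 3,4-dihydroxybenzaldehyde | O=Cc1ccc(O)c(O)c1 | starting material
2 | 2,2-diphenyl-1,3-benzodioxole-5-carbaldehyde | O=Cc1ccc2c(c1)OC(c1ccccc1)(c1ccccc1)O2 | intermediate
3 | malonic acid | OC(=O)CC(=O)O | starting material
4 | (E)-3-(2,2-diphenyl-1,3-benzodioxol-5-yl)prop-2-enoic acid | OC(=O)/C=C/c1ccc2c(c1)OC(c1ccccc1)(c1ccccc1)O2 | intermediate
5 | tert-butyl 2-(dimethoxyphosphoryl)acetate | COP(=O)(OC)CC(=O)OC(C)(C)C | starting material
6 | tert-butyl 2-diazo-2-(dimethoxyphosphoryl)acetate | COP(=O)(OC)C(=[N+]=[N-])C(=O)OC(C)(C)C | intermediate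
7 | tert-butyl 2-(dimethoxyphosphoryl)-2-{[(E)-3-(2,2-diphenyl-1,3-benzodioxol-5-yl)prop-2-enoyl]oxy}acetate (racemic) | COP(=O)(OC)C(OC(=O)/C=C/c1ccc2c(c1)OC(c1ccccc1)(c1ccccc1)O2)C(=O)OC(C)(C)C | intermediate
8 | (R)-danshensu, (2R)-3-(3,4-dihydroxyphenyl)-2-hydroxypropanoic acid | O[C@H](Cc1ccc(O)c(O)c1)C(=O)O | starting material
9 | tert-butyl (2R)-3-(3,4-dihydroxyphenyl)-2-hydroxypropanoate | O[C@H](Cc1ccc(O)c(O)c1)C(=O)OC(C)(C)C | intermediate
10 | tert-butyl (2R)-3-(2,2-diphenyl-1,3-benzodioxol-5-yl)-2-hydroxypropanoate | O[C@H](Cc1ccc2c(c1)OC(c1ccccc1)(c1ccccc1)O2)C(=O)OC(C)(C)C | intermediate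
11 | 4-methoxybenzyl alcohol | COc1ccc(CO)cc1 | starting material
12 | 2-chloro-N-methoxy-N-methylacetamide | ClCC(=O)N(C)OC | starting material
13 | N-methoxy-2-[(4-methoxybenzyl)oxy]-N-methylacetamide | COc1ccc(COCC(=O)N(C)OC)cc1 | intermediate
14 | 3,3-diethoxyprop-1-yne | C#CC(OCC)OCC | starting material
15 | lithium 3,3-diethoxyprop-1-yn-1-ide | [Li]C#CC(OCC)OCC | intermediate
16 | 5,5-diethoxy-1-[(4-methoxybenzyl)oxy]pent-3-yn-2-one | CCOC(OCC)C#CC(=O)COCc1ccc(OC)cc1 | intermediate
17 | (2S)-5,5-diethoxy-1-[(4-methoxybenzyl)oxy]pent-3-yn-2-ol | CCOC(OCC)C#C[C@@H](COCc1ccc(OC)cc1)O | intermediate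
18 | (2S)-5,5-diethoxy-1-[(4-methoxybenzyl)oxy]pent-3-yn-2-yl methanesulfonate | CCOC(OCC)C#C[C@@H](COCc1ccc(OC)cc1)OS(C)(=O)=O | intermediate
19 | ethyl{(aS)-1,1-diethoxy-5-[(4-methoxybenzyl)oxy]penta-2,3-dien-2-yl}zinc (Zn on the face opposite to the departed mesylate) | CC[Zn]C(C(OCC)OCC)=[C@@]=C([H])COCc1ccc(OC)cc1 | intermediate
20 | (1S,2R)-5,5-diethoxy-1-(2,2-diphenyl-1,3-benzodioxol-5-yl)-2-{[(4-methoxybenzyl)oxy]methyl}pent-3-yn-1-ol (anti) | CCOC(OCC)C#C[C@H](COCc1ccc(OC)cc1)[C@@H](c1ccc2c(c1)OC(c1ccccc1)(c1ccccc1)O2)O | intermediate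
21 | trichloroethylene | ClC=C(Cl)Cl | starting material
22 | (E)-1,2-dichlorovinyl ether of 20 | CCOC(OCC)C#C[C@H](COCc1ccc(OC)cc1)[C@@H](c1ccc2c(c1)OC(c1ccccc1)(c1ccccc1)O2)O/C(Cl)=C\Cl | intermediate
23 | chloroethynyl ether of 20 | CCOC(OCC)C#C[C@H](COCc1ccc(OC)cc1)[C@@H](c1ccc2c(c1)OC(c1ccccc1)(c1ccccc1)O2)OC#CCl | intermediate
24 | lithioethynyl ether of 20 | CCOC(OCC)C#C[C@H](COCc1ccc(OC)cc1)[C@@H](c1ccc2c(c1)OC(c1ccccc1)(c1ccccc1)O2)OC#C[Li] | intermediate
25 | [benzyl(dimethyl)silyl]ethynyl ether of 20, (1S,2R)-1,6-diyne | CCOC(OCC)C#C[C@H](COCc1ccc(OC)cc1)[C@@H](c1ccc2c(c1)OC(c1ccccc1)(c1ccccc1)O2)OC#C[Si](C)(C)Cc1ccccc1 | intermediate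
26 | acetylene | C#C | starting material
27 | (2S,3R)-7-[benzyl(dimethyl)silyl]-4-(diethoxymethyl)-2-(2,2-diphenyl-1,3-benzodioxol-5-yl)-3-{[(4-methoxybenzyl)oxy]methyl}-2,3-dihydro-1-benzofuran | CCOC(OCC)c1ccc([Si](C)(C)Cc3ccccc3)c2c1[C@H](COCc1ccc(OC)cc1)[C@@H](c1ccc3c(c1)OC(c1ccccc1)(c1ccccc1)O3)O2 | intermediate
28 | 7-[hydroxy(dimethyl)silyl] analogue of 27 | CCOC(OCC)c1ccc([Si](C)(C)O)c2c1[C@H](COCc1ccc(OC)cc1)[C@@H](c1ccc3c(c1)OC(c1ccccc1)(c1ccccc1)O3)O2 | intermediate
29 | (2S,3R)-4-(diethoxymethyl)-2-(2,2-diphenyl-1,3-benzodioxol-5-yl)-3-{[(4-methoxybenzyl)oxy]methyl}-2,3-dihydro-1-benzofuran-7-ol | CCOC(OCC)c1ccc(O)c2c1[C@H](COCc1ccc(OC)cc1)[C@@H](c1ccc3c(c1)OC(c1ccccc1)(c1ccccc1)O3)O2 | intermediate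
30 | 7-O-methoxymethyl ether of 29 | CCOC(OCC)c1ccc(OCOC)c2c1[C@H](COCc1ccc(OC)cc1)[C@@H](c1ccc3c(c1)OC(c1ccccc1)(c1ccccc1)O3)O2 | intermediate
31 | (2S,3R)-7-(methoxymethoxy)-2-(2,2-diphenyl-1,3-benzodioxol-5-yl)-3-{[(4-methoxybenzyl)oxy]methyl}-2,3-dihydro-1-benzofuran-4-carbaldehyde | O=Cc1ccc(OCOC)c2c1[C@H](COCc1ccc(OC)cc1)[C@@H](c1ccc3c(c1)OC(c1ccccc1)(c1ccccc1)O3)O2 | intermediate
32 | caffeoyl enol ester from 31 and 7 (E/Z mixture at the new C=C) | CC(C)(C)OC(=O)C(OC(=O)/C=C/c1ccc2c(c1)OC(c1ccccc1)(c1ccccc1)O2)=Cc1ccc(OCOC)c2c1[C@H](COCc1ccc(OC)cc1)[C@@H](c1ccc3c(c1)OC(c1ccccc1)(c1ccccc1)O3)O2 | intermediate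
33 | (2R)-2-caffeoyloxy propanoate, protected, C3 arm CH2OPMB, (2S,3R) ring | O=C(/C=C/c1ccc2c(c1)OC(c1ccccc1)(c1ccccc1)O2)O[C@H](Cc1ccc(OCOC)c2c1[C@H](COCc1ccc(OC)cc1)[C@@H](c1ccc3c(c1)OC(c1ccccc1)(c1ccccc1)O3)O2)C(=O)OC(C)(C)C | intermediate
34 | 3-(hydroxymethyl) compound from 33 | O=C(/C=C/c1ccc2c(c1)OC(c1ccccc1)(c1ccccc1)O2)O[C@H](Cc1ccc(OCOC)c2c1[C@H](CO)[C@@H](c1ccc3c(c1)OC(c1ccccc1)(c1ccccc1)O3)O2)C(=O)OC(C)(C)C | intermediate
35 | (2S,3S)-3-carbaldehyde from 34 | O=C(/C=C/c1ccc2c(c1)OC(c1ccccc1)(c1ccccc1)O2)O[C@H](Cc1ccc(OCOC)c2c1[C@H](C=O)[C@@H](c1ccc3c(c1)OC(c1ccccc1)(c1ccccc1)O3)O2)C(=O)OC(C)(C)C | intermediate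
36 | (2S,3S)-3-carboxylic acid from 34 | O=C(/C=C/c1ccc2c(c1)OC(c1ccccc1)(c1ccccc1)O2)O[C@H](Cc1ccc(OCOC)c2c1[C@H](C(=O)O)[C@@H](c1ccc3c(c1)OC(c1ccccc1)(c1ccccc1)O3)O2)C(=O)OC(C)(C)C | intermediate
37 | fully protected target (three diphenylmethylene ketals, two tert-butyl esters, one MOM ether) | O=C(/C=C/c1ccc2c(c1)OC(c1ccccc1)(c1ccccc1)O2)O[C@H](Cc1ccc(OCOC)c2c1[C@H](C(=O)O[C@H](Cc1ccc3c(c1)OC(c1ccccc1)(c1ccccc1)O3)C(=O)OC(C)(C)C)[C@@H](c1ccc3c(c1)OC(c1ccccc1)(c1ccccc1)O3)O2)C(=O)OC(C)(C)C | intermediate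
38 | CNP0201431.1 | O=C(/C=C/c1ccc(O)c(O)c1)O[C@H](Cc1ccc(O)c2c1[C@H](C(=O)O[C@H](Cc1ccc(O)c(O)c1)C(=O)O)[C@@H](c1ccc(O)c(O)c1)O2)C(=O)O | target

**Totals**
- Total step count: 23.
- Longest linear sequence: 17 steps (steps 7–23).
- Branches: steps 1–2, 3–4 and 5–6.

**Steps most likely to fail**

1. **Step 14** (bears the label).
   - What may go wrong: the electron-rich and thermally fragile ynol ether may be lost through hydration, retro-ene fragmentation or [3,3] shift before the doubly end-capped diyne undergoes oxidative cyclisation. The catalyst may also be consumed by oligomerisation of acetylene.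
   - Fallback (known chemistry): the intramolecular inverse-electron-demand Diels–Alder reaction of 3-(alkynyloxy)pyridazine-4-carbonitriles, which gives 2,3-dihydrobenzofuran-7-carbonitriles with loss of nitrogen. It sets out from 20 and comes back at 29.
   - Route: NaH and commercial 3-chloropyridazine-4-carbonitrile in THF convert 20 by SNAr into the pyridazinyl ether F1. Heating in 1,2-dichlorobenzene at 150–180 °C adds the internal alkyne across C3/C6 of the diazine and expels N2, which gives the trans 7-carbonitrile F2. DIBAL-H followed by buffered hydrolysis gives the 7-carbaldehyde F3. Buffered mCPBA (Baeyer–Villiger, Dakin type) gives the aryl formate F4, and K2CO3/MeOH releases phenol 29.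

2. **Step 11.**
   - What may go wrong: the allenylzinc carries an acetal on the metal-bearing carbon and an allylic ether, so beta- or 1,4-elimination may outrun addition. Discrimination between the anti and syn transition states may also be poor with an aromatic aldehyde.
   - Fallback: an isolable allenylboron reagent is used in place of a transient allenylzinc. It sets out from 17 (with 2) and comes back at 20.
   - Route: ClCO2Me/pyridine gives the propargylic methyl carbonate F5. Cu(I)-catalysed anti-SN2′ borylation (CuOt-Bu, Xantphos, B2pin2, THF) gives the (aR)-allenylboronate F6. Allenylboration of 2 in toluene through the closed six-membered transition state gives the O-boryl ether of the anti alcohol F7, and work-up with triethanolamine or water releases 20.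

3. **Step 19.**
   - What may go wrong: competing saturation of the caffeoyl double bond, or slow turnover because the directing carbonyl is a conjugated and weakly basic cinnamate.
   - Fallback: the stereocentre is set on an enol acetate and the caffeoyl ester bond is made afterwards. It sets out from 31 (with 6 and 4) and comes back at 33.
   - Route: acetic acid and 6 with Rh2(OAc)4 give the acetoxy phosphonate F8. Olefination of 31 (LiCl, DBU) gives the enol acetate F9. Rh-(R,R)-Et-DuPhos hydrogenation, now with no second alkene present, gives the (R)-acetate F10. K2CO3/MeOH gives the (R)-alpha-hydroxy ester F11, and Steglich esterification with 4 gives 33.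

Further compounds
F1 | step 14 | 3-{[(1S,2R)-5,5-diethoxy-1-Ar-2-(PMBOCH2)pent-3-yn-1-yl]oxy}pyridazine-4-carbonitrile | CCOC(OCC)C#C[C@H](COCc1ccc(OC)cc1)[C@@H](c1ccc2c(c1)OC(c1ccccc1)(c1ccccc1)O2)Oc1nnccc1C#N
F2 | step 14 | (2S,3R)-4-(diethoxymethyl)-2-Ar-3-(PMBOCH2)-2,3-dihydro-1-benzofuran-7-carbonitrile | CCOC(OCC)c1ccc(C#N)c2c1[C@H](COCc1ccc(OC)cc1)[C@@H](c1ccc3c(c1)OC(c1ccccc1)(c1ccccc1)O3)O2
F3 | step 14 | (2S,3R)-4-(diethoxymethyl)-2-Ar-3-(PMBOCH2)-2,3-dihydro-1-benzofuran-7-carbaldehyde | CCOC(OCC)c1ccc(C=O)c2c1[C@H](COCc1ccc(OC)cc1)[C@@H](c1ccc3c(c1)OC(c1ccccc1)(c1ccccc1)O3)O2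
F4 | step 14 | (2S,3R)-4-(diethoxymethyl)-2-Ar-3-(PMBOCH2)-2,3-dihydro-1-benzofuran-7-yl formate | CCOC(OCC)c1ccc(OC=O)c2c1[C@H](COCc1ccc(OC)cc1)[C@@H](c1ccc3c(c1)OC(c1ccccc1)(c1ccccc1)O3)O2
F5 | step 11 | (2S)-5,5-diethoxy-1-[(4-methoxybenzyl)oxy]pent-3-yn-2-yl methyl carbonate | CCOC(OCC)C#C[C@@H](COCc1ccc(OC)cc1)OC(=O)OC
F6 | step 11 | 2-{(aR)-1,1-diethoxy-5-[(4-methoxybenzyl)oxy]penta-2,3-dien-2-yl}-4,4,5,5-tetramethyl-1,3,2-dioxaborolane | CC1(C)OB(OC1(C)C)C(C(OCC)OCC)=[C@@]=C([H])COCc1ccc(OC)cc1
F7 | step 11 | O-(pinacolboryl) ether of 20 | CCOC(OCC)C#C[C@H](COCc1ccc(OC)cc1)[C@@H](c1ccc2c(c1)OC(c1ccccc1)(c1ccccc1)O2)OB1OC(C)(C)C(C)(C)O1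
F8 | step 19 | tert-butyl 2-acetoxy-2-(dimethoxyphosphoryl)acetate (racemic) | COP(=O)(OC)C(OC(C)=O)C(=O)OC(C)(C)C
F9 | step 19 | enol acetate from 31 and F8 (E/Z mixture) | CC(=O)OC(=Cc1ccc(OCOC)c2c1[C@H](COCc1ccc(OC)cc1)[C@@H](c1ccc3c(c1)OC(c1ccccc1)(c1ccccc1)O3)O2)C(=O)OC(C)(C)C
F10 | step 19 | tert-butyl (2R)-2-acetoxy-3-[(2S,3R)-7-(methoxymethoxy)-2-Ar-3-(PMBOCH2)-2,3-dihydro-1-benzofuran-4-yl]propanoate | CC(=O)O[C@H](Cc1ccc(OCOC)c2c1[C@H](COCc1ccc(OC)cc1)[C@@H](c1ccc3c(c1)OC(c1ccccc1)(c1ccccc1)O3)O2)C(=O)OC(C)(C)C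
F11 | step 19 | tert-butyl (2R)-2-hydroxy-3-[(2S,3R)-7-(methoxymethoxy)-2-Ar-3-(PMBOCH2)-2,3-dihydro-1-benzofuran-4-yl]propanoate | O[C@H](Cc1ccc(OCOC)c2c1[C@H](COCc1ccc(OC)cc1)[C@@H](c1ccc3c(c1)OC(c1ccccc1)(c1ccccc1)O3)O2)C(=O)OC(C)(C)C
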